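## Retrosynthetic overview

Locants: quinone ring C1 (C=O next to the methyl-bearing C2), C3 (bears the chain), C4, C4a, C8a; side chain C1' to C32' counted from the ring.

1. The target comes from mild oxidation of a 4-hydroxy-1-silyloxynaphthalene, which is made in one operation by a 3+3 anionic annulation. The two halves are ortho-lithiated N,N-diethylbenzamide (benzo ring, C4 as the amide carbon, lithium on C8a) and a C44 α,β-unsaturated acylsilane (C1, C2 with its methyl, C3 and the whole side chain); the new bonds are C1–C8a and C4–C3.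
2. The enabling feature: in the quinone ring, C1(=O)–C2(CH3)=C3 is an enone whose carbonyl carbon C1 sits on benzo carbon C8a, ortho to C4a, which carries the second carbonyl C4. C1 can therefore accept an aryl anion at C8a, and after a Brook shift its β-carbon C3 becomes a nucleophile within reach of C4. Both C1 and C4 end as quinone C=O, so regiochemistry and oxidation level come out right.
3. The acylsilane comes from an enal, and that from an allylic alcohol made by Zr-catalysed carboalumination of a propargyl silyl ether and Pd-catalysed alkenyl–allyl coupling with the C40 allylic chloride (skipped 2E,5E-diene).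
4. The C40 chain comes from two copies of one ω-brominated farnesyl silyl ether and (S)-citronellyl bromide: Cu-catalysed Grignard coupling (C24'–C25'), then sulfone alkylation and reductive desulfonylation (C12'–C13'). The 27R centre comes from the chiral pool; the E olefins come from (2E,6E)-farnesol and an E-selective SeO2 oxidation.
5. Ring order: the benzo ring is bought; the quinone ring is the only ring formed, in step 16, and is oxidised in step 17.

Key step: step 16

Assumption: PhMe2SiLi is used as a titrated THF solution prepared separately from PhMe2SiCl and lithium; the epimers at the sulfone carbon of 12 and at the carbinol carbon of 21 are carried as mixtures because both centres are removed (steps 8 and 15).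

## Route

Step 1
Reactants: 1 (2E,6E)-farnesol
Product: 2 tert-butyl(diphenyl){[(2E,6E)-3,7,11-trimethyldodeca-2,6,10-trien-1-yl]oxy}silane
Conditions: TBDPSCl, imidazole, CH2Cl2, 0 °C to rt
Reagents that add atoms: tert-butyl(chloro)diphenylsilane, CC(C)(C)[Si](Cl)(c1ccccc1)c1ccccc1
Why: Standard silylation of a primary allylic alcohol gives an ether that should survive the Grignard, alkyllithium and hydride reagents of steps 4 to 8.

Step 2
Reactants: 2 farnesyl silyl ether
Product: 3 (2E,6E,10E)-12-[(tert-butyldiphenylsilyl)oxy]-2,6,10-trimethyldodeca-2,6,10-trien-1-ol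
Conditions: SeO2 (0.2 equiv), t-BuOOH, salicylic acid (cat.), CH2Cl2, 0 °C to rt
Reagents that add atoms: tert-butyl hydroperoxide, CC(C)(C)OO (oxygen passed on by catalytic SeO2, O=[Se]=O)
Why: SeO2-catalysed allylic oxidation (ene reaction followed by 2,3-sigmatropic shift) attacks the terminal isopropylidene group of farnesyl derivatives at its (E)-methyl group, so the new allylic alcohol should form with 10E geometry while the inner olefins are left alone.

Step 3
Reactants: 3 ω-hydroxy farnesyl silyl ether
Product: 4 {[(2E,6E,10E)-12-bromo-3,7,11-trimethyldodeca-2,6,10-trien-1-yl]oxy}(tert-butyl)diphenylsilane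
Conditions: CBr4, PPh3, CH2Cl2, 0 °C
Reagents that add atoms: tetrabromomethane, BrC(Br)(Br)Br
Why: Appel bromination converts the primary allylic alcohol into the bromide under neutral conditions without allylic transposition or loss of the silyl ether.

Step 4
Reactants: 5 (S)-citronellyl bromide [(6S)-8-bromo-2,6-dimethyloct-2-ene]; 4 ω-bromo farnesyl silyl ether
Product: 7 tert-butyl(diphenyl){[(2E,6E,10E,15R)-3,7,11,15,19-pentamethylicosa-2,6,10,18-tetraen-1-yl]oxy}silane, via citronellylmagnesium bromide 6 (not isolated)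
Conditions: 5, Mg, THF, 40 °C; then 4, Li2CuCl4 (3 mol %), THF, −78 to 0 °C
Reagents that add atoms: none
Why: Copper-catalysed cross-coupling of the alkyl Grignard reagent with the primary allylic bromide should proceed by SN2 substitution at the CH2Br carbon with retention of the E olefin; the stereocentre is taken unchanged from (S)-citronellyl bromide and is named R from here on only because the CIP ranking of its two chain branches is reversed.

Step 5
Reactants: 7 C25 silyl ether
Product: 8 (2E,6E,10E,15R)-3,7,11,15,19-pentamethylicosa-2,6,10,18-tetraen-1-ol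
Conditions: TBAF, THF, rt
Reagents that add atoms: none
Why: Fluoride-induced desilylation frees the allylic alcohol without touching the olefins.

Step 6
Reactants: 8 C25 allylic alcohol
Product: 10 1-methyl-4-{[(2E,6E,10E,15R)-3,7,11,15,19-pentamethylicosa-2,6,10,18-tetraen-1-yl]sulfonyl}benzene, via allylic bromide 9 (not isolated)
Conditions: PBr3 (0.4 equiv), Et2O, −10 °C; then TolSO2Na, DMF, rt
Reagents that add atoms: sodium 4-methylbenzenesulfinate, [Na+].[O-]S(=O)c1ccc(C)cc1
Why: Bromination of the allylic alcohol with PBr3 followed by SN2 S-alkylation of the sulfinate anion is the standard entry to prenyl-type sulfones and should leave the 2E olefin in place.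

Step 7
Reactants: 10 C25 allylic sulfone; 4 ω-bromo farnesyl silyl ether
Product: 12 tert-butyl(diphenyl){[(2E,6E,10E,14E,18E,22E,27R)-3,7,11,15,19,23,27,31-octamethyl-13-(4-methylphenylsulfonyl)dotriaconta-2,6,10,14,18,22,30-heptaen-1-yl]oxy}silane, via lithiated sulfone 11 (not isolated)
Conditions: n-BuLi, THF, −78 °C; then 4, −78 to −20 °C
Reagents that add atoms: none
Why: Biellmann coupling, in which the sulfone-stabilised allylic carbanion is alkylated at its α-carbon by the primary allylic bromide to form the C12'–C13' bond head to tail; the sulfone-bearing centre forms as a mixture of epimers and is removed in step 8.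

Step 8
Reactants: 12 C40 sulfone
Product: 13 tert-butyl(diphenyl){[(2E,6E,10E,14E,18E,22E,27R)-3,7,11,15,19,23,27,31-octamethyldotriaconta-2,6,10,14,18,22,30-heptaen-1-yl]oxy}silane
Conditions: PdCl2(dppp) (5 mol %), LiBHEt3, THF, 0 °C
Reagents that add atoms: none
Why: Palladium-catalysed reductive desulfonylation (hydride delivery to the less substituted terminus of a π-allylpalladium intermediate) should remove the sulfonyl group with retention of the position and E geometry of the trisubstituted olefin.

Step 9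
Reactants: 13 C40 silyl ether
Product: 14 (2E,6E,10E,14E,18E,22E,27R)-3,7,11,15,19,23,27,31-octamethyldotriaconta-2,6,10,14,18,22,30-heptaen-1-ol
Conditions: TBAF, THF, rt
Reagents that add atoms: none
Why: Fluoride-induced desilylation frees the C40 allylic alcohol without touching the olefins.

Step 10
Reactants: 14 C40 allylic alcohol
Product: 15 (2E,6E,10E,14E,18E,22E,27R)-1-chloro-3,7,11,15,19,23,27,31-octamethyldotriaconta-2,6,10,14,18,22,30-heptaene
Conditions: NCS, Me2S, CH2Cl2, −30 to 0 °C
Reagents that add atoms: N-chlorosuccinimide, O=C1CCC(=O)N1Cl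
Why: Corey–Kim chlorination converts the allylic alcohol into the primary allylic chloride by SN2 displacement of an alkoxysulfonium group, without allylic rearrangement or acid-induced cyclisation of the polyene.

Step 11
Reactants: 16 tert-butyldimethyl(prop-2-yn-1-yloxy)silane; 15 C40 allylic chloride
Product: 18 tert-butyl(dimethyl){[(2E,5E,9E,13E,17E,21E,25E,30R)-2,6,10,14,18,22,26,30,34-nonamethylpentatriaconta-2,5,9,13,17,21,25,33-octaen-1-yl]oxy}silane, via alkenylalane 17 (not isolated)
Conditions: 16, AlMe3 (2.5 equiv), Cp2ZrCl2 (0.25 equiv), CH2Cl2, 0 °C to rt; then 15, Pd(PPh3)4 (5 mol %), THF, rt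
Reagents that add atoms: trimethylaluminium, C[Al](C)C
Why: Zirconium-catalysed carboalumination adds methyl and aluminium syn across the terminal alkyne with methyl on the internal carbon, and the palladium-catalysed alkenyl–allyl Negishi coupling should then join the E-alkenylalane to the primary terminus of the allylic chloride with retention of both olefin geometries to give the skipped 2E,5E-diene.

Step 12
Reactants: 18 C44 silyl ether
Product: 19 (2E,5E,9E,13E,17E,21E,25E,30R)-2,6,10,14,18,22,26,30,34-nonamethylpentatriaconta-2,5,9,13,17,21,25,33-octaen-1-ol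
Conditions: TBAF, THF, 0 °C
Reagents that add atoms: none
Why: Fluoride-induced desilylation frees the allylic alcohol under conditions that do not move the skipped diene.

Step 13
Reactants: 19 C44 allylic alcohol
Product: 20 (2E,5E,9E,13E,17E,21E,25E,30R)-2,6,10,14,18,22,26,30,34-nonamethylpentatriaconta-2,5,9,13,17,21,25,33-octaenal
Conditions: MnO2, hexane/CH2Cl2, rt
Reagents that add atoms: none
Why: MnO2 oxidises the allylic alcohol selectively to the enal under neutral conditions that should not move the skipped diene into conjugation.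

Step 14
Reactants: 20 C44 enal
Product: 21 (2E,5E,9E,13E,17E,21E,25E,30R)-1-[dimethyl(phenyl)silyl]-2,6,10,14,18,22,26,30,34-nonamethylpentatriaconta-2,5,9,13,17,21,25,33-octaen-1-ol (both C1 epimers)
Conditions: PhMe2SiLi, THF, −78 °C; aq NH4Cl at −78 °C
Reagents that add atoms: dimethyl(phenyl)silyllithium, [Li][Si](C)(C)c1ccccc1
Why: 1,2-Addition of the silyllithium reagent to the aldehyde should give the α-silyl carbinol (for a secondary allylic alkoxide the carbon-silyl form is favoured over its Brook-rearranged isomer); the new carbinol centre forms without control and is removed in step 15.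

Step 15
Reactants: 21 α-silyl allylic alcohol
Product: 22 (2E,5E,9E,13E,17E,21E,25E,30R)-1-[dimethyl(phenyl)silyl]-2,6,10,14,18,22,26,30,34-nonamethylpentatriaconta-2,5,9,13,17,21,25,33-octaen-1-one
Conditions: Dess–Martin periodinane, NaHCO3, CH2Cl2, 0 °C
Reagents that add atoms: none
Why: Dess–Martin oxidation of an α-hydroxysilane is a standard route to acylsilanes, and the buffered neutral conditions should preserve the polyene and the skipped diene.

Step 16
Reactants: 23 N,N-diethylbenzamide; 22 C44 acylsilane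
Product: 27 4-{[dimethyl(phenyl)silyl]oxy}-3-methyl-2-[(2E,6E,10E,14E,18E,22E,27R)-3,7,11,15,19,23,27,31-octamethyldotriaconta-2,6,10,14,18,22,30-heptaen-1-yl]naphthalen-1-ol, via aryllithium 24 (not isolated), via silyl alkoxide 25 (not isolated), via siloxyallyllithium 26 (not isolated)
Conditions: 23, s-BuLi, TMEDA, THF, −78 °C; then 22, −78 °C to rt (HMPA if the silyl shift is slow); degassed aq NH4Cl; crude product kept under argon
Reagents that add atoms: none
Why: Proposed new method: the aryllithium 24 should add 1,2 to the very electrophilic acylsilane carbonyl C1 (bond C1–C8a) to give alkoxide 25, whose carbinol carbon is both benzylic and allylic, so a 1,2-Brook shift of silicon from carbon to oxygen should give the delocalised siloxyallyl anion 26, a homoenolate with charge on C3; C3 then attacks the neighbouring diethylamide carbonyl C4 (bond C4–C3), LiNEt2 is expelled and removes the now doubly activated C3–H, and the ring aromatises to the lithium naphtholate of 27. The closest known reaction types are the addition of organolithiums to α,β-unsaturated acylsilanes with Brook rearrangement and γ-trapping of the siloxyallyl anion, the Brook-rearrangement-mediated 3+2 annulation of acryloylsilanes with ketone enolates, and the LDA-induced closure of ortho-allylbenzamides to 1-naphthols. The quinone ring is closed by a 6-(enolendo)-exo-trig acyl substitution at the amide, while the alternative attack through C1 would need a four-membered ring and is excluded. No lasting stereocentre is formed, the remote 27R centre is untouched, and the enone geometry is irrelevant because it is lost in the allyl anion. The step needs 1,2- over 1,4-addition (hard aryllithium, α-methyl group, alkylated β-carbon), Brook shift in preference to lactonisation of 25 onto the amide (aryl and vinyl groups on the carbinol carbon, unreactive tertiary amide, HMPA if required), and an allyl anion with C3 cis to the aryl group (reached by rotation through the benzylic carbanion form and drained by the irreversible closure). Regiochemistry is built in, since the acylsilane oxygen ends on C1 next to the methyl-bearing carbon and the amide oxygen on C4 next to the chain-bearing carbon, and both become quinone carbonyls.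

Step 17
Reactants: 27 naphthohydroquinone monosilyl ether
Product: 28 2-methyl-3-[(2E,6E,10E,14E,18E,22E,27R)-3,7,11,15,19,23,27,31-octamethyldotriaconta-2,6,10,14,18,22,30-heptaen-1-yl]naphthalene-1,4-dione (target)
Conditions: PhI(OAc)2, MeCN/THF/H2O, 0 °C
Reagents that add atoms: none
Why: Two-electron oxidation of the free naphthol by the trivalent iodine reagent should give an O-silylated quinone oxocarbenium ion that loses the silyl group to water and so delivers the quinone directly, while the trisubstituted olefins are not attacked at 0 °C.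

## Compound list

1 | (2E,6E)-farnesol | CC(C)=CCC/C(C)=C/CC/C(C)=C/CO | starting material
2 | tert-butyl(diphenyl){[(2E,6E)-3,7,11-trimethyldodeca-2,6,10-trien-1-yl]oxy}silane | CC(C)=CCC/C(C)=C/CC/C(C)=C/CO[Si](c1ccccc1)(c1ccccc1)C(C)(C)C | intermediate
3 | (2E,6E,10E)-12-[(tert-butyldiphenylsilyl)oxy]-2,6,10-trimethyldodeca-2,6,10-trien-1-ol | OC/C(C)=C/CC/C(C)=C/CC/C(C)=C/CO[Si](c1ccccc1)(c1ccccc1)C(C)(C)C | intermediate
4 | {[(2E,6E,10E)-12-bromo-3,7,11-trimethyldodeca-2,6,10-trien-1-yl]oxy}(tert-butyl)diphenylsilane | BrC/C(C)=C/CC/C(C)=C/CC/C(C)=C/CO[Si](c1ccccc1)(c1ccccc1)C(C)(C)C | intermediate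
5 | (S)-citronellyl bromide, (6S)-8-bromo-2,6-dimethyloct-2-ene | CC(C)=CCC[C@H](C)CCBr | starting material
6 | [(3S)-3,7-dimethyloct-6-en-1-yl]magnesium bromide | CC(C)=CCC[C@H](C)CC[Mg]Br | intermediate
7 | tert-butyl(diphenyl){[(2E,6E,10E,15R)-3,7,11,15,19-pentamethylicosa-2,6,10,18-tetraen-1-yl]oxy}silane | CC(C)=CCC[C@H](C)CCC/C(C)=C/CC/C(C)=C/CC/C(C)=C/CO[Si](c1ccccc1)(c1ccccc1)C(C)(C)C | intermediate
8 | (2E,6E,10E,15R)-3,7,11,15,19-pentamethylicosa-2,6,10,18-tetraen-1-ol | CC(C)=CCC[C@H](C)CCC/C(C)=C/CC/C(C)=C/CC/C(C)=C/CO | intermediate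
9 | (2E,6E,10E,15R)-1-bromo-3,7,11,15,19-pentamethylicosa-2,6,10,18-tetraene | CC(C)=CCC[C@H](C)CCC/C(C)=C/CC/C(C)=C/CC/C(C)=C/CBr | intermediate
10 | 1-methyl-4-{[(2E,6E,10E,15R)-3,7,11,15,19-pentamethylicosa-2,6,10,18-tetraen-1-yl]sulfonyl}benzene | CC(C)=CCC[C@H](C)CCC/C(C)=C/CC/C(C)=C/CC/C(C)=C/CS(=O)(=O)c1ccc(C)cc1 | intermediate
11 | α-lithio derivative of sulfone 10 | CC(C)=CCC[C@H](C)CCC/C(C)=C/CC/C(C)=C/CC/C(C)=C/C([Li])S(=O)(=O)c1ccc(C)cc1 | intermediate
12 | tert-butyl(diphenyl){[(2E,6E,10E,14E,18E,22E,27R)-3,7,11,15,19,23,27,31-octamethyl-13-(4-methylphenylsulfonyl)dotriaconta-2,6,10,14,18,22,30-heptaen-1-yl]oxy}silane (both C13 epimers) | CC(C)=CCC[C@H](C)CCC/C(C)=C/CC/C(C)=C/CC/C(C)=C/C(S(=O)(=O)c1ccc(C)cc1)C/C(C)=C/CC/C(C)=C/CC/C(C)=C/CO[Si](c1ccccc1)(c1ccccc1)C(C)(C)C | intermediate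
13 | tert-butyl(diphenyl){[(2E,6E,10E,14E,18E,22E,27R)-3,7,11,15,19,23,27,31-octamethyldotriaconta-2,6,10,14,18,22,30-heptaen-1-yl]oxy}silane | CC(C)=CCC[C@H](C)CCC/C(C)=C/CC/C(C)=C/CC/C(C)=C/CC/C(C)=C/CC/C(C)=C/CC/C(C)=C/CO[Si](c1ccccc1)(c1ccccc1)C(C)(C)C | intermediate
14 | (2E,6E,10E,14E,18E,22E,27R)-3,7,11,15,19,23,27,31-octamethyldotriaconta-2,6,10,14,18,22,30-heptaen-1-ol | CC(C)=CCC[C@H](C)CCC/C(C)=C/CC/C(C)=C/CC/C(C)=C/CC/C(C)=C/CC/C(C)=C/CC/C(C)=C/CO | intermediate
15 | (2E,6E,10E,14E,18E,22E,27R)-1-chloro-3,7,11,15,19,23,27,31-octamethyldotriaconta-2,6,10,14,18,22,30-heptaene | CC(C)=CCC[C@H](C)CCC/C(C)=C/CC/C(C)=C/CC/C(C)=C/CC/C(C)=C/CC/C(C)=C/CC/C(C)=C/CCl | intermediate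
16 | tert-butyldimethyl(prop-2-yn-1-yloxy)silane | C#CCO[Si](C)(C)C(C)(C)C | starting material
17 | [(1E)-3-{[tert-butyl(dimethyl)silyl]oxy}-2-methylprop-1-en-1-yl]dimethylalane | C[Al](C)/C=C(\C)CO[Si](C)(C)C(C)(C)C | intermediate
18 | tert-butyl(dimethyl){[(2E,5E,9E,13E,17E,21E,25E,30R)-2,6,10,14,18,22,26,30,34-nonamethylpentatriaconta-2,5,9,13,17,21,25,33-octaen-1-yl]oxy}silane | CC(C)=CCC[C@H](C)CCC/C(C)=C/CC/C(C)=C/CC/C(C)=C/CC/C(C)=C/CC/C(C)=C/CC/C(C)=C/C/C=C(\C)CO[Si](C)(C)C(C)(C)C | intermediate
19 | (2E,5E,9E,13E,17E,21E,25E,30R)-2,6,10,14,18,22,26,30,34-nonamethylpentatriaconta-2,5,9,13,17,21,25,33-octaen-1-ol | CC(C)=CCC[C@H](C)CCC/C(C)=C/CC/C(C)=C/CC/C(C)=C/CC/C(C)=C/CC/C(C)=C/CC/C(C)=C/C/C=C(\C)CO | intermediate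
20 | (2E,5E,9E,13E,17E,21E,25E,30R)-2,6,10,14,18,22,26,30,34-nonamethylpentatriaconta-2,5,9,13,17,21,25,33-octaenal | CC(C)=CCC[C@H](C)CCC/C(C)=C/CC/C(C)=C/CC/C(C)=C/CC/C(C)=C/CC/C(C)=C/CC/C(C)=C/C/C=C(\C)C=O | intermediate
21 | (2E,5E,9E,13E,17E,21E,25E,30R)-1-[dimethyl(phenyl)silyl]-2,6,10,14,18,22,26,30,34-nonamethylpentatriaconta-2,5,9,13,17,21,25,33-octaen-1-ol (both C1 epimers) | CC(C)=CCC[C@H](C)CCC/C(C)=C/CC/C(C)=C/CC/C(C)=C/CC/C(C)=C/CC/C(C)=C/CC/C(C)=C/C/C=C(\C)C(O)[Si](C)(C)c1ccccc1 | intermediate
22 | (2E,5E,9E,13E,17E,21E,25E,30R)-1-[dimethyl(phenyl)silyl]-2,6,10,14,18,22,26,30,34-nonamethylpentatriaconta-2,5,9,13,17,21,25,33-octaen-1-one | CC(C)=CCC[C@H](C)CCC/C(C)=C/CC/C(C)=C/CC/C(C)=C/CC/C(C)=C/CC/C(C)=C/CC/C(C)=C/C/C=C(\C)C(=O)[Si](C)(C)c1ccccc1 | intermediate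
23 | N,N-diethylbenzamide | CCN(CC)C(=O)c1ccccc1 | starting material
24 | N,N-diethyl-2-lithiobenzamide | CCN(CC)C(=O)c1ccccc1[Li] | intermediate
25 | lithium alkoxide from addition of 24 to the carbonyl of 22 (tertiary α-silyl carbinolate carrying the 2-(diethylcarbamoyl)phenyl group) | CC(C)=CCC[C@H](C)CCC/C(C)=C/CC/C(C)=C/CC/C(C)=C/CC/C(C)=C/CC/C(C)=C/CC/C(C)=C/C/C=C(\C)C(O[Li])([Si](C)(C)c1ccccc1)c1ccccc1C(=O)N(CC)CC | intermediate
26 | siloxyallyllithium formed from 25 by Brook shift (drawn with lithium on C3) | CC(C)=CCC[C@H](C)CCC/C(C)=C/CC/C(C)=C/CC/C(C)=C/CC/C(C)=C/CC/C(C)=C/CC/C(C)=C/CC([Li])C(C)=C(O[Si](C)(C)c1ccccc1)c1ccccc1C(=O)N(CC)CC | intermediate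
27 | 4-{[dimethyl(phenyl)silyl]oxy}-3-methyl-2-[(2E,6E,10E,14E,18E,22E,27R)-3,7,11,15,19,23,27,31-octamethyldotriaconta-2,6,10,14,18,22,30-heptaen-1-yl]naphthalen-1-ol | CC(C)=CCC[C@H](C)CCC/C(C)=C/CC/C(C)=C/CC/C(C)=C/CC/C(C)=C/CC/C(C)=C/CC/C(C)=C/Cc1c(C)c(O[Si](C)(C)c2ccccc2)c2ccccc2c1O | intermediate
28 | 2-methyl-3-[(2E,6E,10E,14E,18E,22E,27R)-3,7,11,15,19,23,27,31-octamethyldotriaconta-2,6,10,14,18,22,30-heptaen-1-yl]naphthalene-1,4-dione | CC(C)=CCC[C@H](C)CCC/C(C)=C/CC/C(C)=C/CC/C(C)=C/CC/C(C)=C/CC/C(C)=C/CC/C(C)=C/CC1=C(C)C(=O)c2ccccc2C1=O | target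

## Step count and risks

Total step count: 17. Longest linear sequence: 17 steps (1 to 28; bromide 4 is used in steps 4 and 7).

Steps most likely to fail:

1. Step 16 (proposed new method). The alkoxide 25 may lactonise onto the amide before the silyl shift, the aryllithium may deprotonate the doubly allylic CH2 next to the enone instead of adding, or the allyl anion may not reach the geometry needed for closure. Fallback, which makes the same two ring bonds one after the other by known chemistry, sets out from alcohol 19. PBr3 (Et2O, −10 °C) should give the allylic bromide F1. Aryllithium 24, made as in step 16, is transmetalated with MgBr2·OEt2 to the arylmagnesium bromide F2 and allylated with F1 (CuBr·SMe2 cat., THF, −78 °C to rt) at its primary carbon to give the ortho-allylbenzamide F3. LDA (THF, −78 °C to rt) should then deprotonate the benzylic, allylic CH2 of F3 and close the ring by the known anionic annulation of ortho-allylbenzamides to the 1-naphthol F4. Oxidation of the free para position of F4 with Co(salen) and O2 in DMF/THF (or (KSO3)2NO) should give the quinone, so the route is rejoined at 28.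

2. Step 14. Conjugate addition of the silyl anion, deprotonation of the acidic doubly allylic γ-CH2 of the skipped dienal, or Brook rearrangement of the alkoxide in the flask may compete with 1,2-addition. Fallback sets out from enal 20. Pinnick oxidation (NaClO2, NaH2PO4, 2-methyl-2-butene, t-BuOH/H2O) should give the carboxylic acid F5. Coupling with morpholine (EDC·HCl, DMAP, CH2Cl2) gives the morpholine amide F6. Acyl substitution of F6 with PhMe2SiLi (THF, −78 °C), which stops at a stable tetrahedral intermediate that cannot undergo a Brook shift, should give the acylsilane on work-up, so the route is rejoined at 22.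

3. Step 11. Carboalumination of the silyl ether may be incomplete or regio-unselective, and the π-allylpalladium intermediate may undergo allylic transposition or E/Z erosion during coupling. Fallback sets out from chloride 15. Copper-mediated alkylation of prop-2-yn-1-ol (CuI, K2CO3, NaI, DMF, rt) at the primary allylic carbon should give the skipped enynol F7. Hydroxyl-directed anti-carbomagnesiation (MeMgBr, CuI 10 mol %, THF, −20 °C to rt) places methyl on the alkyne carbon next to the carbinol and magnesium on the far carbon in the chelated alkenylmagnesium alkoxide F8. Protonolysis of F8 (aq NH4Cl) gives the 2E allylic alcohol, so the route is rejoined at 19 and silyl ether 18 is skipped.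

Further compounds

F1 | step 16 | (2E,5E,9E,13E,17E,21E,25E,30R)-1-bromo-2,6,10,14,18,22,26,30,34-nonamethylpentatriaconta-2,5,9,13,17,21,25,33-octaene | CC(C)=CCC[C@H](C)CCC/C(C)=C/CC/C(C)=C/CC/C(C)=C/CC/C(C)=C/CC/C(C)=C/CC/C(C)=C/C/C=C(\C)CBr
F2 | step 16 | [2-(diethylcarbamoyl)phenyl]magnesium bromide | CCN(CC)C(=O)c1ccccc1[Mg]Br
F3 | step 16 | N,N-diethyl-2-[(2E,5E,9E,13E,17E,21E,25E,30R)-2,6,10,14,18,22,26,30,34-nonamethylpentatriaconta-2,5,9,13,17,21,25,33-octaen-1-yl]benzamide | CC(C)=CCC[C@H](C)CCC/C(C)=C/CC/C(C)=C/CC/C(C)=C/CC/C(C)=C/CC/C(C)=C/CC/C(C)=C/C/C=C(\C)Cc1ccccc1C(=O)N(CC)CC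
F4 | step 16 | 3-methyl-2-[(2E,6E,10E,14E,18E,22E,27R)-3,7,11,15,19,23,27,31-octamethyldotriaconta-2,6,10,14,18,22,30-heptaen-1-yl]naphthalen-1-ol | CC(C)=CCC[C@H](C)CCC/C(C)=C/CC/C(C)=C/CC/C(C)=C/CC/C(C)=C/CC/C(C)=C/CC/C(C)=C/Cc1c(C)cc2ccccc2c1O
F5 | step 14 | (2E,5E,9E,13E,17E,21E,25E,30R)-2,6,10,14,18,22,26,30,34-nonamethylpentatriaconta-2,5,9,13,17,21,25,33-octaenoic acid | CC(C)=CCC[C@H](C)CCC/C(C)=C/CC/C(C)=C/CC/C(C)=C/CC/C(C)=C/CC/C(C)=C/CC/C(C)=C/C/C=C(\C)C(=O)O
F6 | step 14 | (2E,5E,9E,13E,17E,21E,25E,30R)-2,6,10,14,18,22,26,30,34-nonamethyl-1-(morpholin-4-yl)pentatriaconta-2,5,9,13,17,21,25,33-octaen-1-one | CC(C)=CCC[C@H](C)CCC/C(C)=C/CC/C(C)=C/CC/C(C)=C/CC/C(C)=C/CC/C(C)=C/CC/C(C)=C/C/C=C(\C)C(=O)N1CCOCC1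
F7 | step 11 | (5E,9E,13E,17E,21E,25E,30R)-6,10,14,18,22,26,30,34-octamethylpentatriaconta-5,9,13,17,21,25,33-heptaen-2-yn-1-ol | CC(C)=CCC[C@H](C)CCC/C(C)=C/CC/C(C)=C/CC/C(C)=C/CC/C(C)=C/CC/C(C)=C/CC/C(C)=C/CC#CCO
F8 | step 11 | 4-methyl-3-[(2E,6E,10E,14E,18E,22E,27R)-3,7,11,15,19,23,27,31-octamethyldotriaconta-2,6,10,14,18,22,30-heptaen-1-yl]-2,5-dihydro-1,2-oxamagnesole (chelated alkenylmagnesium alkoxide) | CC(C)=CCC[C@H](C)CCC/C(C)=C/CC/C(C)=C/CC/C(C)=C/CC/C(C)=C/CC/C(C)=C/CC/C(C)=C/CC1=C(C)CO[Mg]1
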